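- The vessel is closed, stirred and isothermal, and this flask holds half the substrate of the west run, with the same coupling partner and free catalyst.

| flask | substrate | coupling partner | free catalyst | remark | time |
|---|---|---|---|---|---|
| west | 0.18 M | 0.108 M | 0.18 mM | run made earlier |  |
| flask | 0.090 M | 0.108 M | 0.18 mM |  | 50 min |

- west (time / min: target / %, substrate / %): 0.417: 0.9, 97.8; 0.667: 1.8, 97.9; 1.00: 2.0, 96.0; 2.00: 4.5, 93.4; 3.00: 7.0, 89.8; 5.00: 9.9, 83.3

(readings scatter by 0.5 percentage points)

* when, up to 50 min, the flask holds most target
* the amount of target, in percent of the substrate charged, at that time

- the numbers in the tables scatter with a standard deviation of 0.5 percentage points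

- We start with the main step alone and suppose that the catalyst turns over at a steady rate, zero order in substrate, which the west readings do not prove. Target in the west run then grows at v = 0.00356 M min⁻¹, read at 5.00 min, so this flask has an emptying time τ = 25.3 min, the substrate charge over v, with target reaching the full charge.
- Now we add one process: west substrate falls at 0.00601 M min⁻¹, faster than target grows, and the selectivity f, target formed per substrate lost, reads 59.3%. If that gap is a parallel loss, substrate in this flask lasts 15.0 min, and target stops near f.
- The remaining process, loss of free target, is not sized by these readings; if it runs, it lowers that number. Our own reckoning therefore puts the peak between 15.0 min and 25.3 min, at or a little under 59.3%.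
- The forecast gives 20 min and 30%, a time inside our window and an amount below ours: “the target peaks near 30% when about 30% of the substrate remains”.
- The flask gives 58.2% at 22.6 min, and at that peak it holds 0.949% substrate, not the forecast's about 30%.

    coupling partner + free catalyst ⇌ catalyst intermediate A (K = 15.0 M⁻¹, k = 4100 M⁻¹ min⁻¹)
    substrate + catalyst intermediate A → catalyst intermediate B (k = 1.10 × 10⁵ M⁻¹ min⁻¹)
    catalyst intermediate B ⇌ catalyst intermediate C (K = 1.50, k = 770 min⁻¹)
    catalyst intermediate C → by-product + catalyst intermediate D (k = 420 min⁻¹)
    catalyst intermediate D → free catalyst + target (k = 26.0 min⁻¹)
    target ⇌ isomer of the product (K = 3.10, k = 0.0470 min⁻¹)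
    substrate ⇌ dormant form (K = 0.340, k = 0.0140 min⁻¹)

- Up to the best time, v gives 89.4% of the charge turned over, and this flask holds 91.2% as target plus isomer of the product. The forward step from target to isomer has a half-life of 14.7 min, shorter than τ, and 33.0% isomer stands beside the target at that time.
- For the neighbour read at 12 min, the time as a fraction of τ gives 47.4% turned over. The neighbour, computed, holds 39.6% target and 11.5% isomer, together 51.1%, with 40.0% substrate left.

The earlier runs and the new flask come from a simulation for substances that don't exist; scatter was added.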